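The target is the cyclic enol ether of a 2-substituted cyclohexane-1,3-dione; the route exploits its vinylogous ester O1–C8a=C4a–C5=O (chromenone numbering), which spans the dihydropyran and cyclohexenone rings. The carbocycle is disconnected at C5–C6 and C4a–C8a into a ketene (C4a=C5=O) and a cyclobutanone enol ether (C8a, C8, C7, C6) carried on O1. In one operation an intramolecular ketene–alkoxycyclobutene [2+2] cycloaddition should make both bonds and close the pyran ring, and strain-driven opening of the resulting bicyclo[2.2.0]hexanone enlarges the four-membered ring to the 3-alkoxycyclohexenone. The precursor is an open-chain anti-3-silyloxy-5-(cyclobutenyloxy)docosanoate, assembled from a chiral-pool Wittig reagent and hexadecanal.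

Key step: step 6

Remark: compounds 1, 2 and 6 are assumed to be commercially available. The three new sp3 centres of the transient cycloadduct 11 are left unassigned because the same operation erases them.

Step 1
Reactants: 1 methyl (3R)-3-[(tert-butyldimethylsilyl)oxy]-5-oxo-6-(triphenylphosphoranylidene)hexanoate; 2 hexadecanal
Product: 3 methyl (3R,6E)-3-[(tert-butyldimethylsilyl)oxy]-5-oxodocos-6-enoate
Conditions: toluene, 90 °C
Reagents that add atoms: none
Why: Wittig olefination of the aliphatic aldehyde with the keto-stabilized ylide should give the E-enone, and the silyl ether and the ester are inert to the neutral ylide.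

Step 2
Reactants: 3 methyl (3R,6E)-3-[(tert-butyldimethylsilyl)oxy]-5-oxodocos-6-enoate
Product: 4 methyl (3R,5R,6E)-3-[(tert-butyldimethylsilyl)oxy]-5-hydroxydocos-6-enoate
Conditions: (S)-2-methyl-CBS-oxazaborolidine (20 mol%), BH3·SMe2, THF, −30 °C; MeOH quench
Reagents that add atoms: none
Why: Corey–Bakshi–Shibata reduction, in which the (S)-oxazaborolidine binds the ketone with the alkenyl group as the large substituent and delivers hydride to the face that gives the (5R)-allylic alcohol, so the new C5 centre (anti to the C3 silyloxy group) is set by the catalyst and not by the substrate.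

Step 3
Reactants: 4 methyl (3R,5R,6E)-3-[(tert-butyldimethylsilyl)oxy]-5-hydroxydocos-6-enoate
Product: 5 methyl (3R,5S)-3-[(tert-butyldimethylsilyl)oxy]-5-hydroxydocosanoate
Conditions: H2 (1 atm), 5% Pt/C, EtOAc, rt
Reagents that add atoms: none
Why: Heterogeneous catalytic hydrogenation saturates the disubstituted alkene without touching the carbinol centre (its descriptor changes from R to S only through the priority rules), Pt being chosen over Pd to limit allylic isomerization and C–O hydrogenolysis, and the neutral medium keeps the 5-hydroxy ester from lactonizing.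

Step 4
Reactants: 5 methyl (3R,5S)-3-[(tert-butyldimethylsilyl)oxy]-5-hydroxydocosanoate; 6 2-(cyclobut-1-en-1-yl)-4,4,5,5-tetramethyl-1,3,2-dioxaborolane
Product: 7 methyl (3R,5S)-3-[(tert-butyldimethylsilyl)oxy]-5-(cyclobut-1-en-1-yloxy)docosanoate
Conditions: 6 (3 equiv), Cu(OAc)2 (2 equiv), Et3N (4 equiv), 4 Å molecular sieves, CH2Cl2, dry air, rt; chromatography on Et3N-deactivated silica
Reagents that add atoms: 6 2-(cyclobut-1-en-1-yl)-4,4,5,5-tetramethyl-1,3,2-dioxaborolane, CC1(C)OB(OC1(C)C)C1=CCC1
Why: Chan–Lam oxidative C–O coupling, in which the alkenyl group passes from boron to copper and reductive elimination from a high-valent copper alkoxide forms the enol ether O–C(sp2) bond, leaving the C5–O bond and its configuration untouched.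

Step 5
Reactants: 7 methyl (3R,5S)-3-[(tert-butyldimethylsilyl)oxy]-5-(cyclobut-1-en-1-yloxy)docosanoate
Product: 8 potassium (3R,5S)-3-[(tert-butyldimethylsilyl)oxy]-5-(cyclobut-1-en-1-yloxy)docosanoate
Conditions: TMSOK (1.05 equiv), THF, rt; evaporation and trituration, no acid
Reagents that add atoms: potassium trimethylsilanolate, C[Si](C)(C)[O-].[K+]
Why: Nucleophilic cleavage of the methyl ester by silanolate (anhydrous saponification) gives the carboxylate salt without aqueous acid, so the acid-labile enol ether and the silyl ether should survive.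

Step 6
Reactants: 8 potassium (3R,5S)-3-[(tert-butyldimethylsilyl)oxy]-5-(cyclobut-1-en-1-yloxy)docosanoate
Product: 12 (2S,4R)-4-[(tert-butyldimethylsilyl)oxy]-2-heptadecyl-3,4,7,8-tetrahydro-2H-chromen-5(6H)-one, via 2-acyloxy-1-methylpyridinium iodide 9 (not isolated), via aldoketene 10 (not isolated), via alkoxybicyclo[2.2.0]hexanone cycloadduct 11 (not isolated)
Conditions: 2-chloro-1-methylpyridinium iodide (1.5 equiv), Et3N (5 equiv), MeCN–toluene, 80 °C, 8 added over 6 h, high dilution
Reagents that add atoms: none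
Why: Proposed new method: triethylamine converts the activated ester 9 into aldoketene 10, whose electrophilic carbonyl carbon (C5) is attacked by the nucleophilic CH carbon (C6) of the tethered 1-alkoxycyclobutene while the resulting cyclobutyl oxocarbenium carbon (C8a) is captured by the ketene alpha carbon (C4a), an intramolecular [2+2] ketene–enol ether cycloaddition that gives the 1-alkoxybicyclo[2.2.0]hexan-2-one 11. In 11 the central C6–C8a bond joins the alkoxy-bearing donor carbon to the carbon alpha to the ketone, so it should break heterolytically in a retro-aldol sense with release of the strain of both four-membered rings, and loss of the C4a proton then leaves the 3-alkoxycyclohex-2-enone. The closest known reaction types are the intramolecular ketene–alkene [2+2] cycloaddition of ketenes generated from carboxylic acid derivatives and amine base, and the two-carbon ring expansion of cyclic silyl enol ethers through ketene cycloadducts and retro-aldol opening to cycloalkane-1,3-diones; their combination on an alkoxycyclobutene has not been shown. The dihydropyran ring closes as the six-membered ring of a fused bicycle in the cycloaddition (four-atom tether, the ketene alpha carbon bonding to the oxygen-bearing alkene carbon), and the carbocycle arises by enlargement of the cyclobutene by the two ketene carbons. No stereocentre of the product is made, since C4a, C6 and C8a end as sp2 or CH2 carbons and the carbinol centres C2 and C4 are not touched. The step needs the fused regiochemistry and ring closure in preference to ketene dimerization, which the polarity of the enol ether (oxygen on the tethered carbon) and slow addition at high dilution should secure.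

Step 7
Reactants: 12 (2S,4R)-4-[(tert-butyldimethylsilyl)oxy]-2-heptadecyl-3,4,7,8-tetrahydro-2H-chromen-5(6H)-one
Product: 13 (2S,4R)-2-heptadecyl-4-hydroxy-3,4,7,8-tetrahydro-2H-chromen-5(6H)-one
Conditions: TBAF, AcOH, THF, 0 °C to rt
Reagents that add atoms: none
Why: Fluoride-mediated desilylation of the allylic TBS ether, buffered with acetic acid so that the vinylogous ester and the C4 carbinol do not suffer elimination, should liberate the target without touching either stereocentre.

Compound list
1 | methyl (3R)-3-[(tert-butyldimethylsilyl)oxy]-5-oxo-6-(triphenylphosphoranylidene)hexanoate | O=C(C=P(c1ccccc1)(c1ccccc1)c1ccccc1)C[C@@H](O[Si](C)(C)C(C)(C)C)CC(=O)OC | starting material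
2 | hexadecanal | CCCCCCCCCCCCCCCC=O | starting material
3 | methyl (3R,6E)-3-[(tert-butyldimethylsilyl)oxy]-5-oxodocos-6-enoate | CCCCCCCCCCCCCCC/C=C/C(=O)C[C@@H](O[Si](C)(C)C(C)(C)C)CC(=O)OC | intermediate
4 | methyl (3R,5R,6E)-3-[(tert-butyldimethylsilyl)oxy]-5-hydroxydocos-6-enoate | CCCCCCCCCCCCCCC/C=C/[C@H](O)C[C@@H](O[Si](C)(C)C(C)(C)C)CC(=O)OC | intermediate
5 | methyl (3R,5S)-3-[(tert-butyldimethylsilyl)oxy]-5-hydroxydocosanoate | CCCCCCCCCCCCCCCCC[C@H](O)C[C@@H](O[Si](C)(C)C(C)(C)C)CC(=O)OC | intermediate
6 | 2-(cyclobut-1-en-1-yl)-4,4,5,5-tetramethyl-1,3,2-dioxaborolane | CC1(C)OB(OC1(C)C)C1=CCC1 | starting material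
7 | methyl (3R,5S)-3-[(tert-butyldimethylsilyl)oxy]-5-(cyclobut-1-en-1-yloxy)docosanoate | CCCCCCCCCCCCCCCCC[C@H](OC1=CCC1)C[C@@H](O[Si](C)(C)C(C)(C)C)CC(=O)OC | intermediate
8 | potassium (3R,5S)-3-[(tert-butyldimethylsilyl)oxy]-5-(cyclobut-1-en-1-yloxy)docosanoate | CCCCCCCCCCCCCCCCC[C@H](OC1=CCC1)C[C@@H](O[Si](C)(C)C(C)(C)C)CC(=O)[O-].[K+] | intermediate
9 | 1-methyl-2-{[(3R,5S)-3-[(tert-butyldimethylsilyl)oxy]-5-(cyclobut-1-en-1-yloxy)docosanoyl]oxy}pyridinium iodide | CCCCCCCCCCCCCCCCC[C@H](OC1=CCC1)C[C@@H](O[Si](C)(C)C(C)(C)C)CC(=O)Oc1cccc[n+]1C.[I-] | intermediate (not isolated)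
10 | (3R,5S)-3-[(tert-butyldimethylsilyl)oxy]-5-(cyclobut-1-en-1-yloxy)docos-1-en-1-one (aldoketene) | CCCCCCCCCCCCCCCCC[C@H](OC1=CCC1)C[C@@H](O[Si](C)(C)C(C)(C)C)C=C=O | intermediate (not isolated)
11 | [2+2] cycloadduct: the pyran ring (O1, C2, C3, C4, C4a, C8a; 2S-heptadecyl, 4R-silyloxy) fused at C4a–C8a to a bicyclo[2.2.0]hexan-2-one with bridgeheads C8a (bearing O1) and C6 and the ketone at C5; new centres unassigned | CCCCCCCCCCCCCCCCC[C@H]1C[C@@H](O[Si](C)(C)C(C)(C)C)C2C(=O)C3CCC23O1 | intermediate (not isolated)
12 | (2S,4R)-4-[(tert-butyldimethylsilyl)oxy]-2-heptadecyl-3,4,7,8-tetrahydro-2H-chromen-5(6H)-one | CCCCCCCCCCCCCCCCC[C@H]1C[C@@H](O[Si](C)(C)C(C)(C)C)C2=C(CCCC2=O)O1 | intermediate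
13 | (2S,4R)-2-heptadecyl-4-hydroxy-3,4,7,8-tetrahydro-2H-chromen-5(6H)-one | CCCCCCCCCCCCCCCCC[C@H]1C[C@@H](O)C2=C(CCCC2=O)O1 | target

Total step count: 7
Longest linear sequence: 7 steps (from 1 and 2 to 13)

Steps most likely to fail

1. Step 6 (proposed new method). The ketene may dimerize, or the first C5–C6 bond may form without the ring closure at C4a–C8a, leaving a C-acylated cyclobutenyl ether. The enol ether may also be cleaved by the ammonium salt before it reacts. The fallback uses known chemistry, makes the same two bonds one after the other, sets out from 5 and comes back at 12. Silylation of 5 (TESCl, imidazole, CH2Cl2) would give methyl (3R,5S)-3-[(tert-butyldimethylsilyl)oxy]-5-[(triethylsilyl)oxy]docosanoate F1. Me2AlSEt (from AlMe3 and EtSH, CH2Cl2) would convert the ester into S-ethyl (3R,5S)-3-[(tert-butyldimethylsilyl)oxy]-5-[(triethylsilyl)oxy]docosanethioate F2. Fukuyama coupling with (4-ethoxy-4-oxobutyl)zinc bromide and catalytic PdCl2(PPh3)2 (toluene–THF, rt) would form the C5–C6 bond and give ethyl (7R,9S)-7-[(tert-butyldimethylsilyl)oxy]-5-oxo-9-[(triethylsilyl)oxy]hexacosanoate F3. Dieckmann-type cyclization (KOtBu, THF, 0 °C) would form the C4a–C8a bond and give 2-[(1R,3S)-1-[(tert-butyldimethylsilyl)oxy]-3-[(triethylsilyl)oxy]icosyl]cyclohexane-1,3-dione F4. PPTS in MeOH would remove the triethylsilyl group selectively, and warming in toluene over molecular sieves should condense the freed hydroxyl with a ring carbonyl to give 12.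

2. Step 4. Transfer of the alkenyl group from boron to copper may be slow with the hindered secondary alcohol, so protodeboronation and homocoupling of the boronate compete. The amine base may induce lactonization of the 5-hydroxy ester, and the enol ether may hydrolyse during purification. The fallback sets out from 5 and comes back at 7. Acid-catalysed exchange with 1,1-dimethoxycyclobutane (catalytic PPTS, benzene, removal of methanol) would give the mixed ketal methyl (3R,5S)-3-[(tert-butyldimethylsilyl)oxy]-5-[(1-methoxycyclobutyl)oxy]docosanoate F5. Ionization of the less hindered methoxy group and deprotonation (TMSOTf, iPr2NEt, CH2Cl2, −20 °C) should then eliminate methanol to give 7.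

3. Step 2. Facial selectivity may be poor if the bias of the beta-silyloxy ketone opposes the catalyst. The fallback sets the C5 centre by inversion, sets out from 3 and comes back at 5. Reduction with the enantiomeric (R)-oxazaborolidine and BH3·SMe2 would give methyl (3R,5S,6E)-3-[(tert-butyldimethylsilyl)oxy]-5-hydroxydocos-6-enoate F6. Hydrogenation as in step 3 would give methyl (3R,5R)-3-[(tert-butyldimethylsilyl)oxy]-5-hydroxydocosanoate F7. Mitsunobu reaction (4-nitrobenzoic acid, PPh3, DIAD, THF, 0 °C) would invert C5 to methyl (3R,5S)-3-[(tert-butyldimethylsilyl)oxy]-5-[(4-nitrobenzoyl)oxy]docosanoate F8. Methanolysis (K2CO3, MeOH, 0 °C) should then give 5.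

Further compounds
F1 | step 6 | methyl (3R,5S)-3-[(tert-butyldimethylsilyl)oxy]-5-[(triethylsilyl)oxy]docosanoate | CCCCCCCCCCCCCCCCC[C@H](O[Si](CC)(CC)CC)C[C@@H](O[Si](C)(C)C(C)(C)C)CC(=O)OC
F2 | step 6 | S-ethyl (3R,5S)-3-[(tert-butyldimethylsilyl)oxy]-5-[(triethylsilyl)oxy]docosanethioate | CCCCCCCCCCCCCCCCC[C@H](O[Si](CC)(CC)CC)C[C@@H](O[Si](C)(C)C(C)(C)C)CC(=O)SCC
F3 | step 6 | ethyl (7R,9S)-7-[(tert-butyldimethylsilyl)oxy]-5-oxo-9-[(triethylsilyl)oxy]hexacosanoate | CCCCCCCCCCCCCCCCC[C@H](O[Si](CC)(CC)CC)C[C@@H](O[Si](C)(C)C(C)(C)C)CC(=O)CCCC(=O)OCC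
F4 | step 6 | 2-[(1R,3S)-1-[(tert-butyldimethylsilyl)oxy]-3-[(triethylsilyl)oxy]icosyl]cyclohexane-1,3-dione | CCCCCCCCCCCCCCCCC[C@H](O[Si](CC)(CC)CC)C[C@@H](O[Si](C)(C)C(C)(C)C)C1C(=O)CCCC1=O
F5 | step 4 | methyl (3R,5S)-3-[(tert-butyldimethylsilyl)oxy]-5-[(1-methoxycyclobutyl)oxy]docosanoate | CCCCCCCCCCCCCCCCC[C@H](OC1(OC)CCC1)C[C@@H](O[Si](C)(C)C(C)(C)C)CC(=O)OC
F6 | step 2 | methyl (3R,5S,6E)-3-[(tert-butyldimethylsilyl)oxy]-5-hydroxydocos-6-enoate | CCCCCCCCCCCCCCC/C=C/[C@@H](O)C[C@@H](O[Si](C)(C)C(C)(C)C)CC(=O)OC
F7 | step 2 | methyl (3R,5R)-3-[(tert-butyldimethylsilyl)oxy]-5-hydroxydocosanoate | CCCCCCCCCCCCCCCCC[C@@H](O)C[C@@H](O[Si](C)(C)C(C)(C)C)CC(=O)OC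
F8 | step 2 | methyl (3R,5S)-3-[(tert-butyldimethylsilyl)oxy]-5-[(4-nitrobenzoyl)oxy]docosanoate | CCCCCCCCCCCCCCCCC[C@H](OC(=O)c1ccc(cc1)[N+](=O)[O-])C[C@@H](O[Si](C)(C)C(C)(C)C)CC(=O)OC
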